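**Assumption:** the target has no stereocentre and no stereogenic double bond, so it is made as the single achiral compound drawn.

## Retrosynthetic overview

1. The phenol is freed last from its methyl ether; the amide comes from a 2,6-disubstituted aniline and decanoyl chloride; the aniline comes from a nitroarene.
2. The pyridine is the only ring that is built (the benzene ring is bought): it comes from a 2-ethoxy-3,4-dihydro-2H-pyran, a masked 1,5-keto aldehyde, with hydroxylamine as nitrogen source.
3. The dihydropyran comes from an aryl enone and ethyl vinyl ether by hetero-Diels–Alder reaction.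
4. Key C–C bond: intermolecular aldol addition of acetone to 3-methoxy-2-nitrobenzaldehyde, then dehydration to the enone; this bond becomes C3–C4 of the pyridine.
5. Ring order: benzene (purchased), then dihydropyran (temporary O-ring), then pyridine.

## Route

**Step 1**
Reactants: 1 3-methoxy-2-nitrobenzaldehyde; 2 acetone
Product: 3 (R)-4-hydroxy-4-(3-methoxy-2-nitrophenyl)butan-2-one (R-enriched)
Conditions: L-proline (30 mol%), acetone/DMSO 1:4, rt, 24–48 h
Reagents that add atoms: none
Why: Proline-catalysed direct intermolecular aldol addition (List–Barbas enamine catalysis) suits this electron-poor, non-enolisable aldehyde and its neutral conditions avoid the hydroxide-driven Baeyer–Drewsen indigo pathway of 2-nitrobenzaldehydes; the carbinol centre forms mainly as R through the hydrogen-bonded Houk–List transition state, but it is erased in step 2, so its purity does not matter.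

**Step 2**
Reactants: 3 (R)-4-hydroxy-4-(3-methoxy-2-nitrophenyl)butan-2-one
Product: 5 (E)-4-(3-methoxy-2-nitrophenyl)but-3-en-2-one, via mesylate 4 (not isolated)
Conditions: MsCl (1.5 equiv), Et3N (3 equiv), CH2Cl2, 0 °C → rt
Reagents that add atoms: methanesulfonyl chloride, CS(=O)(=O)Cl (its atoms are in 4 only)
Why: O-mesylation followed by Et3N-induced E1cB elimination of the β-mesyloxy ketone gives the conjugated enone with the thermodynamically favoured E geometry and removes the stereocentre.

**Step 3**
Reactants: 5 (E)-4-(3-methoxy-2-nitrophenyl)but-3-en-2-one; 6 ethyl vinyl ether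
Product: 7 2-ethoxy-4-(3-methoxy-2-nitrophenyl)-6-methyl-3,4-dihydro-2H-pyran (racemic cis/trans mixture)
Conditions: ethyl vinyl ether (10 equiv), Yb(fod)3 (5 mol%; fod = 6,6,7,7,8,8,8-heptafluoro-2,2-dimethyloctane-3,5-dionate), ClCH2CH2Cl, sealed tube, 60 °C
Reagents that add atoms: none
Why: Lewis-acid-catalysed inverse-electron-demand hetero-Diels–Alder reaction of the 1-oxadiene with the electron-rich vinyl ether, the nucleophilic CH2 terminus bonding to the enone β-carbon; the two new stereocentres (mainly cis by endo addition, racemic) are left uncontrolled because both are destroyed in step 4.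

**Step 4**
Reactants: 7 2-ethoxy-4-(3-methoxy-2-nitrophenyl)-6-methyl-3,4-dihydro-2H-pyran
Product: 10 4-(3-methoxy-2-nitrophenyl)-2-methylpyridine, via keto oxime 8 (not isolated), via N-hydroxy-1,4-dihydropyridine 9 (not isolated)
Conditions: NH2OH·HCl (3 equiv), MeCN, reflux; aq. NaHCO3 work-up
Reagents that add atoms: hydroxylamine hydrochloride, NO.Cl
Why: Knoevenagel–Stobbe-type pyridine synthesis in which acidic hydroxylamine opens the cyclic acetal to the 1,5-keto aldehyde oxime, which cyclises and aromatises by loss of two molecules of water, the N–O bond acting as internal oxidant so that no separate oxidation is needed.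

**Step 5**
Reactants: 10 4-(3-methoxy-2-nitrophenyl)-2-methylpyridine
Product: 11 2-methoxy-6-(2-methylpyridin-4-yl)aniline
Conditions: H2 (1 atm), 10% Pd/C, EtOH, rt
Reagents that add atoms: none
Why: Heterogeneous catalytic hydrogenation reduces the aryl nitro group cleanly to the aniline under conditions that leave the pyridine ring and the aryl methyl ether untouched.

**Step 6**
Reactants: 11 2-methoxy-6-(2-methylpyridin-4-yl)aniline; 12 decanoyl chloride
Product: 13 N-[2-methoxy-6-(2-methylpyridin-4-yl)phenyl]decanamide
Conditions: pyridine (3 equiv), DMAP (5 mol%), CH2Cl2, 0 °C → rt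
Reagents that add atoms: none
Why: N-acylation with an acid chloride under nucleophilic catalysis (acylpyridinium transfer) overcomes the steric shielding of the 2,6-disubstituted aniline, which is the only acylatable nucleophile present.

**Step 7**
Reactants: 13 N-[2-methoxy-6-(2-methylpyridin-4-yl)phenyl]decanamide
Product: 15 echinoclathrine A, via aryloxydibromoborane 14 (not isolated)
Conditions: BBr3 (4 equiv), CH2Cl2, −78 °C → rt; then H2O, aq. NaHCO3 (pH 7)
Reagents that add atoms: boron tribromide, BrB(Br)Br (its atoms are in 14 only)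
Why: Lewis-acid aryl methyl ether cleavage in which BBr3 coordinates the ether oxygen and bromide attacks the methyl group (SN2), the excess reagent covering coordination to the pyridine and amide, and aqueous hydrolysis of the B–O bond releases the phenol.

## Compound list

1 | 3-methoxy-2-nitrobenzaldehyde | COc1cccc(C=O)c1[N+](=O)[O-] | starting material
2 | acetone | CC(C)=O | starting material
3 | (R)-4-hydroxy-4-(3-methoxy-2-nitrophenyl)butan-2-one (R-enriched) | CC(=O)C[C@@H](O)c1cccc(OC)c1[N+](=O)[O-] | intermediate
4 | (R)-1-(3-methoxy-2-nitrophenyl)-3-oxobutyl methanesulfonate | CC(=O)C[C@@H](OS(C)(=O)=O)c1cccc(OC)c1[N+](=O)[O-] | intermediate (not isolated)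
5 | (E)-4-(3-methoxy-2-nitrophenyl)but-3-en-2-one | CC(=O)/C=C/c1cccc(OC)c1[N+](=O)[O-] | intermediate
6 | ethyl vinyl ether | C=COCC | starting material
7 | 2-ethoxy-4-(3-methoxy-2-nitrophenyl)-6-methyl-3,4-dihydro-2H-pyran (racemic cis/trans mixture, stereocentres not defined) | CCOC1CC(C=C(C)O1)c1cccc(OC)c1[N+](=O)[O-] | intermediate
8 | 3-(3-methoxy-2-nitrophenyl)-5-oxohexanal oxime (racemic, E/Z mixture) | CC(=O)CC(CC=NO)c1cccc(OC)c1[N+](=O)[O-] | intermediate (not isolated)
9 | 1-hydroxy-4-(3-methoxy-2-nitrophenyl)-2-methyl-1,4-dihydropyridine (racemic) | CC1=CC(C=CN1O)c1cccc(OC)c1[N+](=O)[O-] | intermediate (not isolated)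
10 | 4-(3-methoxy-2-nitrophenyl)-2-methylpyridine | COc1cccc(-c2ccnc(C)c2)c1[N+](=O)[O-] | intermediate
11 | 2-methoxy-6-(2-methylpyridin-4-yl)aniline | COc1cccc(-c2ccnc(C)c2)c1N | intermediate
12 | decanoyl chloride | CCCCCCCCCC(=O)Cl | starting material
13 | N-[2-methoxy-6-(2-methylpyridin-4-yl)phenyl]decanamide | CCCCCCCCCC(=O)Nc1c(OC)cccc1-c1ccnc(C)c1 | intermediate
14 | dibromo[2-(decanoylamino)-3-(2-methylpyridin-4-yl)phenoxy]borane | CCCCCCCCCC(=O)Nc1c(OB(Br)Br)cccc1-c1ccnc(C)c1 | intermediate (not isolated)
15 | echinoclathrine A, N-[2-hydroxy-6-(2-methylpyridin-4-yl)phenyl]decanamide | CCCCCCCCCC(=O)Nc1c(O)cccc1-c1ccnc(C)c1 | target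

## Summary

Total step count: 7. Longest linear sequence: 7 steps (from 1).

**Steps most likely to fail**

Step 3 (hetero-Diels–Alder reaction). β-Aryl methyl enones are sluggish heterodienes, the ortho-nitroaryl group is twisted and bulky, and the vinyl ether can polymerise. The fallback sets out from 5. Hosomi–Sakurai conjugate allylation (allyltrimethylsilane, TiCl4, CH2Cl2, −78 °C) gives racemic 4-(3-methoxy-2-nitrophenyl)hept-6-en-2-one F3. Ozonolysis (O3, CH2Cl2/MeOH, −78 °C; then Me2S) gives 3-(3-methoxy-2-nitrophenyl)-5-oxohexanal F4, the open-chain form of 7. Treatment with NH2OH·HCl in MeCN at reflux, as in step 4, then gives pyridine 10, where the route is rejoined.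

Step 1 (aldol addition). The aldehyde is flanked by a nitro group, which may slow the enamine addition, and any basic drift risks the indigo-type side reaction. The fallback sets out from 1. A Mukaiyama aldol addition with commercial 2-(trimethylsilyloxy)propene and BF3·OEt2 in CH2Cl2 at −78 °C, followed by aqueous work-up, gives racemic 4-hydroxy-4-(3-methoxy-2-nitrophenyl)butan-2-one F1. MsCl/Et3N as in step 2 converts it through racemic 1-(3-methoxy-2-nitrophenyl)-3-oxobutyl methanesulfonate F2 into enone 5, where the route is rejoined.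

Step 7 (demethylation). The pyridine and amide bind BBr3, and an ortho-hydroxy anilide can cyclise to a benzoxazole under acidic conditions on warming. The fallback sets out from 11 and changes the order of events. Demethylation with 48% aqueous HBr at reflux gives 2-amino-3-(2-methylpyridin-4-yl)phenol F5. Exhaustive acylation with 12 (2.2 equiv, pyridine, CH2Cl2) gives 2-(decanoylamino)-3-(2-methylpyridin-4-yl)phenyl decanoate F6. K2CO3 in MeOH at rt then cleaves only the aryl ester and gives 15, where the route ends.

## Further compounds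

F1 | step 1 | racemic 4-hydroxy-4-(3-methoxy-2-nitrophenyl)butan-2-one | CC(=O)CC(O)c1cccc(OC)c1[N+](=O)[O-]
F2 | step 1 | racemic 1-(3-methoxy-2-nitrophenyl)-3-oxobutyl methanesulfonate | CC(=O)CC(OS(C)(=O)=O)c1cccc(OC)c1[N+](=O)[O-]
F3 | step 3 | racemic 4-(3-methoxy-2-nitrophenyl)hept-6-en-2-one | CC(=O)CC(CC=C)c1cccc(OC)c1[N+](=O)[O-]
F4 | step 3 | racemic 3-(3-methoxy-2-nitrophenyl)-5-oxohexanal | CC(=O)CC(CC=O)c1cccc(OC)c1[N+](=O)[O-]
F5 | step 7 | 2-amino-3-(2-methylpyridin-4-yl)phenol | Cc1cc(-c2cccc(O)c2N)ccn1
F6 | step 7 | 2-(decanoylamino)-3-(2-methylpyridin-4-yl)phenyl decanoate | CCCCCCCCCC(=O)Nc1c(OC(=O)CCCCCCCCC)cccc1-c1ccnc(C)c1
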